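## The problem

Target 14 is 3,5-dihydroxy-7-methoxy-4-oxo-2-phenyl-4H-chromen-8-yl butanoate, a flavonol with an unsubstituted phenyl as ring B and oxygen on every ring A position except C6. It has no stereocentre, so the difficulty is regiochemical: O3 and O5 must end as free hydroxyls, O7 as a methyl ether and O8 as a butanoate. The aryl butanoate will not survive hydroxide, alkoxide or the boron and aluminium halides used for ether cleavage, so it has to go on late and the last deprotection has to be neutral. The 5,8-quinol that precedes it is oxidised by air in base, and a free 3-OH would compete in every alkylation and acylation, so O3 must stay masked to the end. O8 lies para to O5 and ortho to O7, a pattern that no cheap phenol supplies ready-made. The enabling feature is that C5, C7 and C8a carry oxygen while C4a carries the acyl carbon C4: ring A is an acylphloroglucinol, the pattern of a poly-β-keto chain folded by Claisen condensation. The C4a–C8a bond can therefore be made by attack of an active methylene on an ester carbonyl. The phloroglucinol so formed is symmetric about the acyl group, so closure of ring C has no regiochemical choice, and the one oxygen the fold does not supply, O8, sits para to the chelated 5-OH where persulfate oxidation reaches it.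

## Retrosynthesis

Chain atoms are numbered C1 (ester carbon) to C9 (benzoyl carbon); flavone atoms carry the usual chromone numbers.

**14 to 13 (O3–CH2Ph).** The last cut removes a benzyl group from O3. Benzyl is the one ether here that comes off under neutral conditions, which the butanoate requires; a methyl or acyl group on O3 would need a Lewis acid or base. The forward hydrogenolysis must spare the aryl ester and the C2=C3 bond.

**13 to 12 (O8–acyl).** The butanoate is cut next, so the ester meets only one later step. In quinol 12 the 5-OH is hydrogen-bonded to the C4 carbonyl and the 8-OH is not, which is the basis for mono-acylation.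

**12 to 10 by way of 11 (C8–O).** Removing O8 returns ring A to the phloroglucinol pattern. Carrying O8 from the start would break the symmetry that makes ring C closure unambiguous and would leave the polyketide logic. The forward step is a para-selective hydroxylation directed by the 5-phenoxide (Elbs oxidation through aryl sulfate 11); C6, the ortho position, must stay untouched.

**10 to 9 (O7–CH3).** The 7-OH is the most acidic phenol of 9 and the 5-OH is chelated, so one equivalent of methylating agent should suffice. Methylating only after ring C exists keeps the earlier phloroglucinol symmetric.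

**9 to 8 (O1–C2).** Opening ring C at O1–C2 gives the o-hydroxyaryl 1,3-diketone 8 at the flavonol oxidation level with O3 already in place. Chalcone or flavanone cuts would demand a later dehydrogenation or C3 oxidation. The forward step is an acid cyclodehydration mild enough for the benzyl ether.

**8 to 7 (C4a–C8a, the key cut).** The aromatic ring is unfolded to tetraketo ester 7 by cutting the bond between chain C6 and C1. The neighbouring cut, C4–C4a (acylation of bought phloroglucinol), is legitimate and is kept as a fallback. The Claisen cut reduces ring A to a linear chain of acetate-level pieces and sets three ring oxygens and the acyl group in one event. The forward reaction must fold by Claisen condensation and not by aldol addition.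

**7 to 5 and 6 (chain C8–C9, flavone C2–C3).** The benzoyl group is cut from the terminal carbon. In the polyanion of 5 that carbon is the last deprotonated and the most nucleophilic, so methyl benzoate 6 should react there. A cut at C6–C7 with a preformed benzoyl-bearing acyl donor would need an electrophile with an acidic CH that quenches the polyanion.

**5 to 3 and 4 (chain C6–C7).** The same logic one stage earlier: the terminal methyl of diketo ester 3, as its trianion, is acylated by methyl benzyloxyacetate 4, which brings O3 already benzylated.

**3 to 1 by way of 2.** Diketo ester 3 is the methanolysis and deacetylation product of dehydroacetic acid 1, a commodity pyranone; ring-opened triacylmethane 2 is the intermediate.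

## Roads not taken

**Alternative 1:** The cut is O1–C2 with introduction of a C3–I bond. Ynone A1, 3-phenyl-1-(2,4,6-trimethoxyphenyl)prop-2-yn-1-one, is treated with ICl; an ortho methoxy oxygen attacks the phenyl-bearing alkyne carbon in a 6-endo sense and loss of the O-methyl group gives 3-iodo-5,7-dimethoxyflavone A2.
- Merits: A1 is one acylation away from commercial materials, the iodocyclization is dependable for electron-rich aryl ynones, and no polyanion is needed.
- Weak points: A2 carries iodine where the target has a hydroxyl, so a C–O bond must still be made on a 3-iodochromone. Both ring A oxygens arrive as methyl ethers, so O5 must be demethylated with a boron or aluminium halide before the persulfate step, and that reagent is incompatible with a 3-O-benzyl group, which fixes the order of events. O8 is still missing, so the same Elbs oxidation is needed.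
- Comparison: this road is probably one or two steps shorter, and its early steps are more robust than polyanion chemistry. The chosen plan sets against that an O3 that is present and correctly protected from the first acylation, free 5- and 7-hydroxyls differentiated by chelation without ether cleavage, and no halogen-to-oxygen exchange.

**Alternative 2:** The cut is C4a–C5, with ring A grown on a preformed pyranone. Cyclobutenone A3, 3-(benzyloxy)-6-(1-hydroxy-2-methoxy-4-oxocyclobut-2-en-1-yl)-2-phenyl-4H-pyran-4-one, opens on heating to a dienylketene whose ketene carbon bonds to pyranone C5; tautomerization gives quinol A4, identical with compound 12.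
- Merits: the para relation of O5 and O8, the 7-methoxy group and the C6–H are all fixed by mechanism, and the low-yielding persulfate step disappears. On regiocontrol at O8 this road is better than the chosen one.
- Weak points: A3 requires 1,2-addition of a C6-metalated 4-pyranone to a methoxycyclobutenedione. 4-Pyranones are prone to ring-opening by strong nucleophiles and bases, the 3-alkoxy-2-aryl pyranone itself takes several steps, and the squarate partner is costly.
- Comparison: the chosen plan uses three cheap esters and a ring closure of a precedented class, and pays for it with the Elbs step.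

**Alternative 3:** The cut is C4–C4a. Acid A5, (Z)-3-[2-(benzyloxy)-3,5-dimethoxyphenoxy]-3-phenylprop-2-enoic acid, is activated (P2O5/MeSO3H or the acid chloride) and acylates the one free carbon ortho to the ether oxygen, giving 8-(benzyloxy)-5,7-dimethoxyflavone A6.
- Merits: O8 is carried in from the start, the closure site is activated by a para and an ortho methoxy group, and only one position can react. It avoids both the polyanions and the persulfate oxidation.
- Weak points: A6 has no oxygen at C3, so the flavone must be hydroxylated later. The strongly acidic closure threatens the benzyl ether. The tetrasubstituted phenol behind A5 is not commercial. O3 and O8 then need a protecting-group exchange, and O5 a selective demethylation, close to the base-labile ester.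
- Comparison: the sequence should come out longer and harsher near the end. The chosen plan has O3 in place from the chain stage and ends with three mild steps.

Key step: step 4

Assumption: the lithium and magnesium polyenolates of steps 2 to 4 are treated as conjugate bases of the numbered compounds, not as separate intermediates; 7 and 8 are racemic at the benzyloxy-bearing carbon and largely enolized.

## Route

Step 1
Reactants: 1 dehydroacetic acid (3-acetyl-4-hydroxy-6-methyl-2H-pyran-2-one)
Product: 3 methyl 3,5-dioxohexanoate, via methyl 2-acetyl-3,5-dioxohexanoate 2 (not isolated)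
Conditions: Mg(OMe)2 (from Mg), MeOH, reflux; cold aq. HCl; distillation
Reagents that add atoms: methanol, CO, delivered as magnesium dimethoxide Mg(OMe)2, C[O-].C[O-].[Mg+2]
Why: Methoxide opens the lactone to the magnesium chelate of triacylmethane 2, which loses its acetyl group as methyl acetate by retro-Claisen cleavage; this alcoholysis with deacylation is an established way to the diketo ester.

Step 2
Reactants: 3 methyl 3,5-dioxohexanoate; 4 methyl 2-(benzyloxy)acetate
Product: 5 methyl 8-(benzyloxy)-3,5,7-trioxooctanoate
Conditions: LiN(i-Pr)2 (4.2 equiv), THF, 0 °C; then 4 (1.0 equiv), −78 to 0 °C; cold aq. HCl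
Reagents that add atoms: none
Why: Terminal acylation of a β-polycarbonyl polyanion: in the trianion of 3 the terminal carbanion is the last formed and most nucleophilic and attacks the ester of 4, while the enolized C1 to C5 array protects the chain's own ester; the extra base takes up the new acidic C6 proton of the product.

Step 3
Reactants: 5 methyl 8-(benzyloxy)-3,5,7-trioxooctanoate; 6 methyl benzoate
Product: 7 methyl 8-(benzyloxy)-3,5,7,9-tetraoxo-9-phenylnonanoate (racemic at C8, enolizable)
Conditions: LiN(i-Pr)2 (5.2 equiv), THF, 0 °C; then 6 (1.1 equiv), 0 to 20 °C; cold aq. HCl, used crude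
Reagents that add atoms: none
Why: The same polyanion aroylation one stage on: the fourth deprotonation can only occur at the benzyloxy-bearing terminal carbon C8, which is benzoylated by the non-enolizable ester; the product is held as its polyenolate until the cold quench, which suppresses premature cyclization.

Step 4
Reactants: 7 methyl 8-(benzyloxy)-3,5,7,9-tetraoxo-9-phenylnonanoate
Product: 8 2-(benzyloxy)-1-phenyl-3-(2,4,6-trihydroxyphenyl)propane-1,3-dione (racemic, enolizable)
Conditions: Mg(OMe)2 (5 equiv), MeOH, 20 to 50 °C; cold 1 M HCl
Reagents that add atoms: none
Why: Mg(OMe)2 holds 7 as a chelated polyenolate; the C6 carbanion adds to the C1 ester carbonyl, methoxide leaves the tetrahedral intermediate and the cyclohexane-1,3,5-trione tautomerizes irreversibly to the phloroglucinol. The closest known reaction type is the base- or Mg(OMe)2-mediated Claisen cyclization of 3,5,7-triketo esters to acylphloroglucinols, the laboratory counterpart of the chalcone synthase fold. Ring A closes as a six-membered carbocycle by 6-exo-trig attack of an enolate carbon on the ester carbonyl. No stereocentre is created; the benzyloxy-bearing carbon stays racemic and becomes sp2 in step 5. The step needs closure from C6 to C1 to win over aldol closures from C2 to C7 and from C4 to C9 and over O-cyclization. C1 carries the only leaving group; C7 is flanked by the acidic C6 and C8 positions and C9 by C8, so both ketones sit in chelated enolates and are poor aldol acceptors; an aldol from C8 to C3 would give a quaternary carbon that cannot aromatize and reverts; any 2-pyranone formed by O-acylation is reopened by methoxide, so the system should drain into the aromatic C-acylation product.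

Step 5
Reactants: 8 2-(benzyloxy)-1-phenyl-3-(2,4,6-trihydroxyphenyl)propane-1,3-dione
Product: 9 3-(benzyloxy)-5,7-dihydroxy-2-phenyl-4H-chromen-4-one
Conditions: p-TsOH·H2O (10 mol%), AcOH, 60 °C
Reagents that add atoms: none
Why: Acid-catalysed cyclodehydration of an o-hydroxyaryl 1,3-diketone, the ring-closing half of the Baker–Venkataraman and Allan–Robinson flavone syntheses: an ortho hydroxyl adds to the benzoyl carbonyl (6-exo-trig) and water is lost. Both ortho hydroxyls are equivalent, and catalytic sulfonic acid in warm AcOH should spare the benzyl ether.

Step 6
Reactants: 9 3-(benzyloxy)-5,7-dihydroxy-2-phenyl-4H-chromen-4-one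
Product: 10 3-(benzyloxy)-5-hydroxy-7-methoxy-2-phenyl-4H-chromen-4-one
Conditions: MeI (1.1 equiv), K2CO3 (1.2 equiv), acetone, 20 to 40 °C
Reagents that add atoms: iodomethane, CI
Why: Williamson etherification at the most acidic, non-chelated 7-OH; the 5-OH is hydrogen-bonded to the C4 carbonyl and is methylated only under forcing conditions, the standard selectivity of 5,7-dihydroxyflavones.

Step 7
Reactants: 10 3-(benzyloxy)-5-hydroxy-7-methoxy-2-phenyl-4H-chromen-4-one
Product: 12 3-(benzyloxy)-5,8-dihydroxy-7-methoxy-2-phenyl-4H-chromen-4-one, via potassium flavon-8-yl sulfate 11 (not isolated)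
Conditions: K2S2O8 (1.2 equiv), aq. KOH, pyridine, 0 to 20 °C, N2; acidify to pH 4 and extract unchanged 10; then 1 M HCl, Na2SO3 (cat.), 60 °C
Reagents that add atoms: potassium peroxodisulfate K2S2O8, [K+].[K+].[O-]S(=O)(=O)OOS(=O)(=O)[O-]
Why: Elbs persulfate oxidation: the 5-phenoxide attacks a peroxide oxygen through its para carbon C8, the only para position and the site established for 5-hydroxy-7-methoxyflavones and flavonol ethers, giving sulfate 11. Dilute acid then hydrolyses 11 at the S–O bond to the quinol.

Step 8
Reactants: 12 3-(benzyloxy)-5,8-dihydroxy-7-methoxy-2-phenyl-4H-chromen-4-one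
Product: 13 3-(benzyloxy)-5-hydroxy-7-methoxy-4-oxo-2-phenyl-4H-chromen-8-yl butanoate
Conditions: (n-PrCO)2O (1.1 equiv), pyridine, CH2Cl2, 0 °C, N2
Reagents that add atoms: butanoic anhydride, CCCC(=O)OC(=O)CCC
Why: Selective O-acylation of the free 8-OH; the 5-OH is deactivated by its hydrogen bond to the C4 carbonyl, the same discrimination that allows selective 8-O-alkylation of 5,8-dihydroxyflavones.

Step 9
Reactants: 13 3-(benzyloxy)-5-hydroxy-7-methoxy-4-oxo-2-phenyl-4H-chromen-8-yl butanoate
Product: 14 3,5-dihydroxy-7-methoxy-4-oxo-2-phenyl-4H-chromen-8-yl butanoate
Conditions: H2 (1 atm), 10% Pd/C, EtOAc, 20 °C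
Reagents that add atoms: none
Why: Neutral hydrogenolysis of the benzyl ether on O3; the aryl butanoate, the methyl ether and the chromone C2=C3 bond are inert under these conditions.

## Compound list

1 | dehydroacetic acid (3-acetyl-4-hydroxy-6-methyl-2H-pyran-2-one) | CC(=O)C1=C(O)C=C(C)OC1=O | starting material
2 | methyl 2-acetyl-3,5-dioxohexanoate | COC(=O)C(C(C)=O)C(=O)CC(C)=O | intermediate
3 | methyl 3,5-dioxohexanoate | COC(=O)CC(=O)CC(C)=O | intermediate
4 | methyl 2-(benzyloxy)acetate | COC(=O)COCc1ccccc1 | starting material
5 | methyl 8-(benzyloxy)-3,5,7-trioxooctanoate | COC(=O)CC(=O)CC(=O)CC(=O)COCc1ccccc1 | intermediate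
6 | methyl benzoate | COC(=O)c1ccccc1 | starting material
7 | methyl 8-(benzyloxy)-3,5,7,9-tetraoxo-9-phenylnonanoate (racemic) | COC(=O)CC(=O)CC(=O)CC(=O)C(OCc1ccccc1)C(=O)c1ccccc1 | intermediate
8 | 2-(benzyloxy)-1-phenyl-3-(2,4,6-trihydroxyphenyl)propane-1,3-dione (racemic) | Oc1cc(O)c(C(=O)C(OCc2ccccc2)C(=O)c2ccccc2)c(O)c1 | intermediate
9 | 3-(benzyloxy)-5,7-dihydroxy-2-phenyl-4H-chromen-4-one | Oc1cc(O)c2c(=O)c(OCc3ccccc3)c(-c3ccccc3)oc2c1 | intermediate
10 | 3-(benzyloxy)-5-hydroxy-7-methoxy-2-phenyl-4H-chromen-4-one | COc1cc(O)c2c(=O)c(OCc3ccccc3)c(-c3ccccc3)oc2c1 | intermediate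
11 | potassium 3-(benzyloxy)-5-hydroxy-7-methoxy-4-oxo-2-phenyl-4H-chromen-8-yl sulfate | [K+].[O-]S(=O)(=O)Oc1c(OC)cc(O)c2c(=O)c(OCc3ccccc3)c(-c3ccccc3)oc12 | intermediate
12 | 3-(benzyloxy)-5,8-dihydroxy-7-methoxy-2-phenyl-4H-chromen-4-one | COc1cc(O)c2c(=O)c(OCc3ccccc3)c(-c3ccccc3)oc2c1O | intermediate
13 | 3-(benzyloxy)-5-hydroxy-7-methoxy-4-oxo-2-phenyl-4H-chromen-8-yl butanoate | CCCC(=O)Oc1c(OC)cc(O)c2c(=O)c(OCc3ccccc3)c(-c3ccccc3)oc12 | intermediate
14 | 3,5-dihydroxy-7-methoxy-4-oxo-2-phenyl-4H-chromen-8-yl butanoate | CCCC(=O)Oc1c(OC)cc(O)c2c(=O)c(O)c(-c3ccccc3)oc12 | target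

## Step count and risks

Total step count: 9. Longest linear sequence: 9 steps, from 1 to 14.

**Step 4 (key step).** The chain may fold the wrong way. Aldol closure from C2 to C7 or from C4 to C9 would give resorcinol-type aromatics, and methoxide could cleave the 2-alkoxy-1,3-diketone by retro-Claisen loss of the benzoyl group before ring A has formed. The aldol acceptors are ketones and intrinsically more electrophilic than the ester, so the outcome rests on chelation and on the irreversibility of aromatization. Fallback, setting out from 4 and 6 and returning at 9, with ring A bought instead of made: crossed Claisen condensation of 4 with 6 (LiN(SiMe3)2, THF, −78 to 0 °C) would give methyl 2-(benzyloxy)-3-oxo-3-phenylpropanoate F1 (racemic). Heating F1 with phloroglucinol without solvent at about 240 °C (Mentzer thermal chromone synthesis) should give 9 directly with loss of methanol and water.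

**Step 3.** The fourth deprotonation may be incomplete, or the α-benzyloxy carbanion may decompose (for example by a 1,2-shift of the benzyl group) before it is acylated. The polyketone may also cyclize during the quench. A tetra-anion with an alkoxy-substituted terminus is more basic and more crowded than the methyl-terminated cases on which this reaction type is established; step 2 shares these concerns to a lesser degree. Fallback, setting out from 5 and returning at 9, with the benzoyl group brought in after ring A exists: Mg(OMe)2 in MeOH should close triketo ester 5 by the same Claisen fold to 2-(benzyloxy)-1-(2,4,6-trihydroxyphenyl)ethan-1-one F2. Allan–Robinson condensation of F2 with benzoic anhydride and PhCO2Na at 180 °C would give 3-(benzyloxy)-5-hydroxy-4-oxo-2-phenyl-4H-chromen-7-yl benzoate F3, and aq. KOH in EtOH would remove the benzoate to give 9.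

**Step 7.** Conversion in persulfate oxidations is usually incomplete. The quinol may be over-oxidized to the quinone in the alkaline medium, and the benzyl ether may be lost during acid hydrolysis of sulfate 11 if the acid is too strong or too hot. Fallback, setting out from 10 and returning at 12, by an oxidation–reduction sequence: Teuber oxidation of 10 with (KSO3)2NO in buffered aqueous acetone (KH2PO4) would give 3-(benzyloxy)-7-methoxy-2-phenyl-4H-chromene-4,5,8-trione F4, and reduction of F4 with aqueous Na2S2O4 should give 12 without any acid step.

**Step 8.** Over-acylation at the chelated 5-OH, or air oxidation of the quinol under basic conditions, would lower the return of the mono-ester. Fallback, setting out from 12 and returning at 13, by temporary masking of the chelated site: BF3·OEt2 in CH2Cl2 would convert 12 into the O4,O5-difluoroboron chelate of 3-(benzyloxy)-5,8-dihydroxy-7-methoxy-2-phenyl-4H-chromen-4-one F5. Butanoyl chloride and Et3N would acylate the only remaining hydroxyl to give the O4,O5-difluoroboron chelate of 3-(benzyloxy)-5-hydroxy-7-methoxy-4-oxo-2-phenyl-4H-chromen-8-yl butanoate F6, and warming F6 in aqueous MeOH at 60 °C should release 13.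

## Further compounds

F1 | step 4 | methyl 2-(benzyloxy)-3-oxo-3-phenylpropanoate (racemic) | COC(=O)C(OCc1ccccc1)C(=O)c1ccccc1
F2 | step 3 | 2-(benzyloxy)-1-(2,4,6-trihydroxyphenyl)ethan-1-one | O=C(COCc1ccccc1)c1c(O)cc(O)cc1O
F3 | step 3 | 3-(benzyloxy)-5-hydroxy-4-oxo-2-phenyl-4H-chromen-7-yl benzoate | O=C(Oc1cc(O)c2c(=O)c(OCc3ccccc3)c(-c3ccccc3)oc2c1)c1ccccc1
F4 | step 7 | 3-(benzyloxy)-7-methoxy-2-phenyl-4H-chromene-4,5,8-trione | COC1=CC(=O)C2=C(C1=O)OC(c1ccccc1)=C(OCc1ccccc1)C2=O
F5 | step 8 | O4,O5-difluoroboron chelate of 3-(benzyloxy)-5,8-dihydroxy-7-methoxy-2-phenyl-4H-chromen-4-one | COC1=CC2=C3C(=[O+][B-](F)(F)O2)C(OCc2ccccc2)=C(c2ccccc2)OC3=C1O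
F6 | step 8 | O4,O5-difluoroboron chelate of 3-(benzyloxy)-5-hydroxy-7-methoxy-4-oxo-2-phenyl-4H-chromen-8-yl butanoate | COC1=CC2=C3C(=[O+][B-](F)(F)O2)C(OCc2ccccc2)=C(c2ccccc2)OC3=C1OC(=O)CCC
A1 | alternative 1 | 3-phenyl-1-(2,4,6-trimethoxyphenyl)prop-2-yn-1-one | COc1cc(OC)c(C(=O)C#Cc2ccccc2)c(OC)c1
A2 | alternative 1 | 3-iodo-5,7-dimethoxy-2-phenyl-4H-chromen-4-one | COc1cc(OC)c2c(=O)c(I)c(-c3ccccc3)oc2c1
A3 | alternative 2 | 3-(benzyloxy)-6-(1-hydroxy-2-methoxy-4-oxocyclobut-2-en-1-yl)-2-phenyl-4H-pyran-4-one (racemic) | COC1=CC(=O)C1(O)c1cc(=O)c(OCc2ccccc2)c(-c2ccccc2)o1
A4 | alternative 2 | 3-(benzyloxy)-5,8-dihydroxy-7-methoxy-2-phenyl-4H-chromen-4-one (identical with 12) | COc1cc(O)c2c(=O)c(OCc3ccccc3)c(-c3ccccc3)oc2c1O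
A5 | alternative 3 | (Z)-3-[2-(benzyloxy)-3,5-dimethoxyphenoxy]-3-phenylprop-2-enoic acid | OC(=O)/C=C(\Oc1cc(OC)cc(OC)c1OCc1ccccc1)c1ccccc1
A6 | alternative 3 | 8-(benzyloxy)-5,7-dimethoxy-2-phenyl-4H-chromen-4-one | COc1cc(OC)c2c(=O)cc(-c3ccccc3)oc2c1OCc1ccccc1
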